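From early times on, target in the grey run, where substrate was fed, rose roughly with the square of time, from 5.2% after 2.00 min to 18.8% after 4.00 min, so 3.62 times as much in twice the time, which is what I expected of a steady feed reacting at first order in substrate, and I took dissolved gas as steady.

all flasks: catalyst 0.75 mM

| run | substrate | gas phase | remark | time |
|---|---|---|---|---|
| ochre | 16 mM (fed, over 4.0 min) | 1.2 mM (held) | run made earlier |  |
| grey | 25 mM (fed, over 4.0 min) | 1.2 mM (held) | run made earlier |  |
| Thursday's | 29 mM (fed, over 4.0 min) | 1.2 mM (held) |  | 6.0 min |
| Wednesday's | 20 mM | 1.2 mM | everything together at the start | 4.0 min |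

| run | time / min | target / % |
|---|---|---|
| ochre | 0.333 | 0 |
| ochre | 0.500 | 0 |
| ochre | 1.00 | 1.2 |
| ochre | 1.50 | 4.5 |
| ochre | 2.50 | 7.3 |
| ochre | 4.00 | 21.8 |
| grey | 0.667 | 0.6 |
| grey | 1.33 | 2.5 |
| grey | 2.00 | 5.2 |
| grey | 3.00 | 10.9 |
| grey | 4.00 | 18.8 |

(each reading ± 1 percentage point)

- at the start none of the gas is dissolved
- steps under discussion: gas phase <-> dissolved gas; substrate + dissolved gas + catalyst -> catalyst + target; dissolved gas -> decomposed reagent
- percentages count the whole charge, also what has not yet gone in

1. the flask that ends with the higher amount of target, in percent of the substrate charged, or "neither" when 2 percentage points or less lies between them (Thursday's / Wednesday's / neither)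
2. final target, as a percentage of the substrate charged, in Thursday's
3. final target, as a percentage of the substrate charged, in Wednesday's

I left this note for the bench. At held gas and fixed catalyst, first order gives one percentage curve at any charge, so I averaged the ochre and grey end-of-feed readings to 20.3%, their gap being 3 percentage points at a scatter of 1 point each. For a feed lasting tf, that percentage is about (x/2)(1 − x/3), where x is k·tf. Ignoring the bracket gave x = 0.406; putting that back gave 0.470, and one more round gave 0.481. So k, the pseudo-first-order constant, meaning the fraction of the substrate present that turns to target each minute, read from those runs with their feed of 4.0 min, was 0.120 min⁻¹.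

I expected Thursday's flask to hold about 79.4% substrate when its feed ended, and 37.6% target after 2.00 min more. I expected Wednesday's to reach 38.2% target, a gap of 0.6 points, smaller than the margin. Since k was read at 0.75 mM of catalyst and 1.2 mM of gas, I wrote that neither was to be touched.

The forecast, lower than my figures, said neither, with 35% for Thursday's and 33.5% for Wednesday's, noting that “Starting with no dissolved gas at full substrate costs a bit”. The flasks gave neither: 37.1% for Thursday's and 37.7% for Wednesday's.

    gas phase ⇌ dissolved gas, rate k1*(csat - [dissolved gas]) (kL = 7.50 s⁻¹)
    substrate + dissolved gas + catalyst → catalyst + target (k = 2200 M⁻² s⁻¹)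
    dissolved gas → decomposed reagent (k = 0.00370 s⁻¹)

In Wednesday's flask the step to target ran with dissolved gas at 1.20 mM and catalyst at 100% of its charge at 2.00 min, while the loss of dissolved gas ran beside it and had made 1.06 mM of decomposed reagent by 4.00 min, when 62.3% of the substrate remained; ln(2)/k gives 5.78 min, and that flask's half-life of substrate by this step at 1.53 min was 5.9 min. With 1.9 mM of catalyst, k scaled by the catalyst charge gives 70.4% target after 4.0 min, and that neighbour of Wednesday's flask ended with 69.7%.

All runs are simulated with constants of no real substance; scatter was added.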